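**Retrosynthetic overview**
1. The 1,2-dioxan-3-ol ring (O1–O2–C3–C4–C5–C6) is a cyclic peroxyhemiketal, the closed form of a γ-hydroperoxy ketone. C3 is a latent ketone, C4 its α-carbon, C5 a CH2, and C6 a fully substituted O-bearing carbon, so C5/C6 are the two carbons of a 1,1-disubstituted alkene. This feature permits a radical/O2 annulation.
2. Key disconnection: C4–C5 and C6–O1 (O2–C3 follows by hemiketalisation) lead to acyclic diene 10, 3-methylpentane-2,4-dione 11 (its second acetyl on C4 is a temporary activating group) and O2. The only ring forms in this step.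
3. The activating acetyl is then removed by retro-Claisen cleavage; C3 and C4 settle through ring–chain tautomerism.
4. Diene 10 comes from methyl ketone 9 (methylenation), 9 from enone 8 (Cu-catalysed asymmetric methyl conjugate addition sets the side-chain stereocentre), 8 from aldehyde 6, and 6 from a Z-selective Wittig reaction of benzaldehyde.

Key step: step 7

Remark 1 (C6 and C4): the C6–O bond forms by O2 capture at a planar tertiary radical whose only chiral neighbour is the 1,3-related side-chain centre, and axial CH3 versus axial CH2R at C6 should differ little in energy. No kinetic or thermodynamic control of C6, or of C4 relative to C6, is therefore assumed; the (3S,4R,6S) isomer is secured by diastereomer separation after step 8, with recycling of the C4 epimer.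

Remark 2 (step 5): both enantiomers of the Josiphos ligand are commercial; the one that delivers methyl to the Re face of C4 of enone 8 (giving 4R) is assumed to be assignable from the known sense for linear (E)-alk-3-en-2-ones.

**Route**

Step 1
Reactants: 1 8-bromooctan-1-ol
Product: 2 (8-hydroxyoctyl)triphenylphosphonium bromide
Conditions: PPh3 (1.1 equiv), MeCN, reflux
Reagents that add atoms: triphenylphosphine, c1ccc(cc1)P(c1ccccc1)c1ccccc1
Why: SN2 quaternisation of triphenylphosphine by a primary bromide (phosphonium salt formation for a Wittig reaction), which the free hydroxyl does not disturb.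

Step 2
Reactants: 2 (8-hydroxyoctyl)triphenylphosphonium bromide, 3 benzaldehyde
Product: 5 (Z)-9-phenylnon-8-en-1-ol, via alkoxide ylide 4 (not isolated)
Conditions: NaHMDS (2.1 equiv), THF, 0 °C; then 3, −78 °C → rt; aq. NH4Cl
Reagents that add atoms: none
Why: Wittig reaction of a lithium-free non-stabilised ylide with an aromatic aldehyde under kinetic control should pass through the cis-oxaphosphetane and give the (Z)-alkene (the second equivalent of base only deprotonates the hydroxyl); residual (E)-isomer would be removed on AgNO3-impregnated silica.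

Step 3
Reactants: 5 (Z)-9-phenylnon-8-en-1-ol
Product: 6 (Z)-9-phenylnon-8-enal
Conditions: TEMPO (10 mol %), PhI(OAc)2 (1.1 equiv), CH2Cl2, rt
Reagents that add atoms: none
Why: TEMPO/oxoammonium oxidation of a primary alcohol stops at the aldehyde and should leave the (Z)-styrene untouched.

Step 4
Reactants: 6 (Z)-9-phenylnon-8-enal, 7 1-(triphenylphosphoranylidene)propan-2-one
Product: 8 (3E,11Z)-12-phenyldodeca-3,11-dien-2-one
Conditions: 7 (1.3 equiv), CH2Cl2, 40 °C
Reagents that add atoms: none
Why: Wittig reaction of a stabilised acyl ylide with an aliphatic aldehyde should give the (E)-enone under thermodynamic control of the oxaphosphetane, without touching the remote (Z)-styrene.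

Step 5
Reactants: 8 (3E,11Z)-12-phenyldodeca-3,11-dien-2-one
Product: 9 (4R,11Z)-4-methyl-12-phenyldodec-11-en-2-one
Conditions: MeMgBr (1.3 equiv), CuBr·SMe2 (5 mol %), Josiphos (6 mol %), t-BuOMe, −75 °C; MeOH, aq. NH4Cl
Reagents that add atoms: methylmagnesium bromide, C[Mg]Br
Why: Copper-catalysed asymmetric conjugate addition of a Grignard reagent to a linear (E)-alk-3-en-2-one, in which the chiral ferrocenyl diphosphine–copper complex delivers methyl to the Re face of C4 and so sets the side-chain stereocentre (4R) under catalyst control.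

Step 6
Reactants: 9 (4R,11Z)-4-methyl-12-phenyldodec-11-en-2-one
Product: 10 (4R,11Z)-2,4-dimethyl-12-phenyldodeca-1,11-diene
Conditions: Ph3PCH3Br (1.5 equiv), KOtBu (1.4 equiv), THF, 0 °C → rt
Reagents that add atoms: methyltriphenylphosphonium bromide, C[P+](c1ccccc1)(c1ccccc1)c1ccccc1.[Br-]
Why: Wittig methylenation of a methyl ketone, in which the stereocentre is β to the carbonyl and cannot epimerise by enolisation.

Step 7
Reactants: 10 (4R,11Z)-2,4-dimethyl-12-phenyldodeca-1,11-diene, 11 3-methylpentane-2,4-dione
Product: 13 1-[(6S)-3-hydroxy-3,4,6-trimethyl-6-[(2R,9Z)-2-methyl-10-phenyldec-9-en-1-yl]-1,2-dioxan-4-yl]ethan-1-one, via hydroperoxy diketone 12 (not isolated)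
Conditions: 11 (4 equiv), Mn(OAc)3·2H2O (0.2 equiv), AcOH, O2 (1 atm) or dry air, 23 °C, dark
Reagents that add atoms: dioxygen, O=O
Why: Mn(III) oxidises its enolate of 11 to the tertiary 1,3-diketonyl radical, which adds to the =CH2 terminus of the 1,1-disubstituted alkene of 10 (C4–C5 bond); the resulting tertiary C6 radical captures triplet O2 (C6–O bond), Mn(II) reduces the peroxyl radical to hydroperoxide 12 (regenerating Mn(III)), and 12 closes onto one of its two equivalent acetyl groups. The closest known reaction type is the Mn(III)-catalysed aerobic peroxidation of 1,1-disubstituted alkenes with 1,3-dicarbonyl compounds to 1,2-dioxan-3-ols, an oxidative [2+2+2] annulation. The 1,2-dioxane ring closes by 6-exo-trig addition of the hydroperoxide oxygen to the ketone C=O (hemiketalisation). C6 arises from O2 capture at a planar radical with no useful bias, so both C6 epimers are expected and are carried on as a mixture (13 is drawn as the 6S series); C3 and C4 of 13 are under thermodynamic control by ring–chain tautomerism, since open form 12 is not stereogenic at C4, and C4 is reset in step 8. The step needs chemoselectivity for the methylidene over the (Z)-styrene and Markovnikov regiochemistry: the bulky tertiary radical should add much faster to an unsubstituted =CH2 than to the alkyl-bearing carbon of a twisted cis-1,2-disubstituted styrene, and addition at CH2 gives the tertiary radical. The room-temperature, thiyl-free, dark conditions should leave the Z geometry intact, and the symmetry of 11 removes any question of which α-carbon or carbonyl reacts.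

Step 8
Reactants: 13 1-[(6S)-3-hydroxy-3,4,6-trimethyl-6-[(2R,9Z)-2-methyl-10-phenyldec-9-en-1-yl]-1,2-dioxan-4-yl]ethan-1-one
Product: 15 (3S,4R,6S)-3,4,6-trimethyl-6-[(2R,9Z)-2-methyl-10-phenyldec-9-en-1-yl]-1,2-dioxan-3-ol, via hydroperoxy ketone 14 (not isolated)
Conditions: NaOMe (0.3 equiv), MeOH, 0 °C → rt; pH 7 phosphate buffer; preparative HPLC
Reagents that add atoms: none
Why: Retro-Claisen deacylation of a non-enolisable 2,2-disubstituted 1,3-diketone (methoxide or the internal peroxy anion attacks an acetyl group of the open form, the ketone enolate is expelled and protonated, and any peracetate is methanolysed) should give 14, which recloses with hydroxyl axial (peroxy-anomeric effect) and C4-methyl equatorial so that C3 follows C4 thermodynamically; C4 is set by protonation and equilibration through 14 without bias relative to C6, so the (3S,4R,6S) isomer would be isolated by HPLC from its C4 and C6 epimers and the (6S) C4-epimer re-equilibrated under the same conditions.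

**Compound list**
1 | 8-bromooctan-1-ol | OCCCCCCCCBr | starting material
2 | (8-hydroxyoctyl)triphenylphosphonium bromide | OCCCCCCCC[P+](c1ccccc1)(c1ccccc1)c1ccccc1.[Br-] | intermediate
3 | benzaldehyde | O=Cc1ccccc1 | starting material
4 | sodium 8-(triphenylphosphoranylidene)octan-1-olate (alkoxide ylide, not isolated) | [Na+].[O-]CCCCCCCC=P(c1ccccc1)(c1ccccc1)c1ccccc1 | intermediate
5 | (Z)-9-phenylnon-8-en-1-ol | OCCCCCCC/C=C\c1ccccc1 | intermediate
6 | (Z)-9-phenylnon-8-enal | O=CCCCCCC/C=C\c1ccccc1 | intermediate
7 | 1-(triphenylphosphoranylidene)propan-2-one | CC(=O)C=P(c1ccccc1)(c1ccccc1)c1ccccc1 | starting material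
8 | (3E,11Z)-12-phenyldodeca-3,11-dien-2-one | CC(=O)/C=C/CCCCCC/C=C\c1ccccc1 | intermediate
9 | (4R,11Z)-4-methyl-12-phenyldodec-11-en-2-one | C[C@H](CCCCCC/C=C\c1ccccc1)CC(C)=O | intermediate
10 | (4R,11Z)-2,4-dimethyl-12-phenyldodeca-1,11-diene | C[C@H](CCCCCC/C=C\c1ccccc1)CC(C)=C | intermediate
11 | 3-methylpentane-2,4-dione | CC(=O)C(C)C(C)=O | starting material
12 | 3-[(2S,4R,11Z)-2-hydroperoxy-2,4-dimethyl-12-phenyldodec-11-en-1-yl]-3-methylpentane-2,4-dione (not isolated; formed together with its 2R epimer) | C[C@H](CCCCCC/C=C\c1ccccc1)C[C@](C)(OO)CC(C)(C(C)=O)C(C)=O | intermediate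
13 | 1-[(6S)-3-hydroxy-3,4,6-trimethyl-6-[(2R,9Z)-2-methyl-10-phenyldec-9-en-1-yl]-1,2-dioxan-4-yl]ethan-1-one (C3/C4 diastereomers in equilibrium; carried on together with the 6R series) | C[C@H](CCCCCC/C=C\c1ccccc1)C[C@@]1(C)CC(C)(C(C)=O)C(C)(O)OO1 | intermediate
14 | (3R,5S,7R,14Z)-5-hydroperoxy-3,5,7-trimethyl-15-phenylpentadec-14-en-2-one (not isolated; in equilibrium with its C3 epimer) | C[C@H](CCCCCC/C=C\c1ccccc1)C[C@](C)(OO)C[C@@H](C)C(C)=O | intermediate
15 | (3S,4R,6S)-3,4,6-trimethyl-6-[(2R,9Z)-2-methyl-10-phenyldec-9-en-1-yl]-1,2-dioxan-3-ol | C[C@H](CCCCCC/C=C\c1ccccc1)C[C@@]1(C)C[C@@H](C)[C@@](C)(O)OO1 | target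

**Step count**
Total steps: 8. Longest linear sequence: 8 steps (1 → 15).

**Steps most likely to fail**

Step 7. The diketonyl radical, or the chain-carrying peroxyl radicals, may also add to the (Z)-styrene, eroding chemoselectivity and Z geometry, and α-oxygenation of 11 may outrun addition to the unactivated alkene. The fallback avoids any carbon-radical addition to an alkene. It sets out from ketone 9: sulfonium-ylide spiroannulation (cyclopropyldiphenylsulfonium tetrafluoroborate, KOH, DMSO) would give 2-methyl-2-[(2R,9Z)-2-methyl-10-phenyldec-9-en-1-yl]-1-oxaspiro[2.2]pentane F1, which would be rearranged with catalytic LiBF4 to 2-methyl-2-[(2R,9Z)-2-methyl-10-phenyldec-9-en-1-yl]cyclobutan-1-one F2. Methylation at the only enolisable α-position (LDA, MeI, THF, −78 °C) would give 2,4-dimethyl-2-[(2R,9Z)-2-methyl-10-phenyldec-9-en-1-yl]cyclobutan-1-one F3, and MeMgBr would give 1,2,4-trimethyl-2-[(2R,9Z)-2-methyl-10-phenyldec-9-en-1-yl]cyclobutan-1-ol F4. Co(acac)2-catalysed aerobic oxidative ring expansion of the cyclobutanol (β-scission of the alkoxy radical toward the fully substituted carbon, O2 capture) would then return to the route at hydroperoxy ketone 14 and hence 15, with the same separation as in step 8.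

Step 8. Base may trigger loss of the peroxide, or acyl transfer may stall at a peracetate instead of completing the deacylation. The fallback removes the activating group without base. It sets out from diene 10: the same Mn(III)/O2 annulation with tert-butyl 2-methyl-3-oxobutanoate in place of 11 would give tert-butyl (6S)-3-hydroxy-3,4,6-trimethyl-6-[(2R,9Z)-2-methyl-10-phenyldec-9-en-1-yl]-1,2-dioxane-4-carboxylate F5. TFA in CH2Cl2 at 0 °C would cleave it to (6S)-3-hydroxy-3,4,6-trimethyl-6-[(2R,9Z)-2-methyl-10-phenyldec-9-en-1-yl]-1,2-dioxane-4-carboxylic acid F6, whose open β-keto acid form should lose CO2 on warming to rt and return to the route at 14, and hence 15.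

Step 5. Competing 1,2-addition and insufficient facial discrimination are possible when MeMgBr is added to a methyl ketone acceptor. The fallback moves the conjugate addition to the thioester class, for which methyl Grignard addition is established, and builds the methyl ketone afterwards. It sets out from aldehyde 6: Wittig reaction with S-ethyl 2-(triphenylphosphoranylidene)ethanethioate would give S-ethyl (2E,10Z)-11-phenylundeca-2,10-dienethioate F7. Cu/Josiphos-catalysed MeMgBr addition would give S-ethyl (3R,10Z)-3-methyl-11-phenylundec-10-enethioate F8, and Me2CuLi (Et2O, −78 °C) would convert the thioester into the methyl ketone, returning to the route at 9.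

**Further compounds**
F1 | step 7 | 2-methyl-2-[(2R,9Z)-2-methyl-10-phenyldec-9-en-1-yl]-1-oxaspiro[2.2]pentane | C[C@H](CCCCCC/C=C\c1ccccc1)CC1(C)OC12CC2
F2 | step 7 | 2-methyl-2-[(2R,9Z)-2-methyl-10-phenyldec-9-en-1-yl]cyclobutan-1-one | C[C@H](CCCCCC/C=C\c1ccccc1)CC1(C)CCC1=O
F3 | step 7 | 2,4-dimethyl-2-[(2R,9Z)-2-methyl-10-phenyldec-9-en-1-yl]cyclobutan-1-one | C[C@H](CCCCCC/C=C\c1ccccc1)CC1(C)CC(C)C1=O
F4 | step 7 | 1,2,4-trimethyl-2-[(2R,9Z)-2-methyl-10-phenyldec-9-en-1-yl]cyclobutan-1-ol | C[C@H](CCCCCC/C=C\c1ccccc1)CC1(C)CC(C)C1(C)O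
F5 | step 8 | tert-butyl (6S)-3-hydroxy-3,4,6-trimethyl-6-[(2R,9Z)-2-methyl-10-phenyldec-9-en-1-yl]-1,2-dioxane-4-carboxylate | C[C@H](CCCCCC/C=C\c1ccccc1)C[C@@]1(C)CC(C)(C(=O)OC(C)(C)C)C(C)(O)OO1
F6 | step 8 | (6S)-3-hydroxy-3,4,6-trimethyl-6-[(2R,9Z)-2-methyl-10-phenyldec-9-en-1-yl]-1,2-dioxane-4-carboxylic acid | C[C@H](CCCCCC/C=C\c1ccccc1)C[C@@]1(C)CC(C)(C(=O)O)C(C)(O)OO1
F7 | step 5 | S-ethyl (2E,10Z)-11-phenylundeca-2,10-dienethioate | CCSC(=O)/C=C/CCCCCC/C=C\c1ccccc1
F8 | step 5 | S-ethyl (3R,10Z)-3-methyl-11-phenylundec-10-enethioate | C[C@H](CCCCCC/C=C\c1ccccc1)CC(=O)SCC
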